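**Strategy.** Both rings of the target are the same 6-heptylresorcylic acid. Ring B differs only by the methoxy group on C5', the carbon para to the C2' hydroxyl, which is the sole free phenol. Everything rests on forming the C5'–O bond last. Constant-current electrolysis of diaryl ether 18 (both carboxyls as benzyl esters, C2'–OH free, C5'–H) in methanol takes four electrons from ring B. It delivers dimethoxy dienone 21 in one operation, with ring A untouched. Diaryl ether 18 is assembled from two copies of one monomer by depside esterification and a Smiles rearrangement. Zinc reduction and hydrogenolysis then give the target.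

Key step: step 10

Remark on stereochemistry: the target has no stereocentre and its diaryl ether axis rotates freely, so it is achiral and there is no enantiomer to choose. Compounds 5–8 are racemic, and their stereocentres disappear in step 3.

Atom labels: ring A is C1 (carboxyl), C2 (heptyl), C4 (OMe), C6 (ether O). Ring B is C1' (carboxyl), C2' (OH), C3' (H), C4' (ether O), C5' (OMe), C6' (heptyl).

Design remark: the acyl partner of the depside coupling must be the free acid 11. The ring A benzyl ester of 18 can therefore be installed only after the aryl shift has released that carboxyl group (step 9).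

Step 1
Reactants: 1 octanal; 2 1-(triphenyl-λ5-phosphanylidene)propan-2-one
Product: 3 (E)-undec-3-en-2-one
Conditions: CH2Cl2, reflux
Reagents that add atoms: none
Why: Wittig olefination with a stabilised acyl ylide is reliable on unbranched aldehydes and should give the E-enone, whose geometry is lost in the next step anyway.

Step 2
Reactants: 3 (E)-undec-3-en-2-one; 4 dimethyl malonate
Product: 6 methyl 6-heptyl-2-hydroxy-4-oxocyclohex-2-ene-1-carboxylate (racemic), via Michael adduct 5 (not isolated)
Conditions: NaOMe (1.1 equiv), MeOH, reflux; then aq. HCl
Reagents that add atoms: none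
Why: Michael addition of the malonate anion, followed by intramolecular Claisen (Dieckmann-type) condensation of the methyl ketone enolate onto one ester, closes the six-membered ring and is driven by the stable 1,3-dione enolate; the two stereocentres form without control and are erased in step 3.

Step 3
Reactants: 6 methyl 6-heptyl-2-hydroxy-4-oxocyclohex-2-ene-1-carboxylate
Product: 9 methyl 2-heptyl-4,6-dihydroxybenzoate, via 3-bromo enolone 7 (not isolated), via 5-bromo enolone 8 (not isolated)
Conditions: Br2 (1.0 equiv), DMF, 0 °C → 80 °C, heating stopped once aromatisation is complete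
Reagents that add atoms: none
Why: Bromination–dehydrobromination aromatisation, in which the enol is brominated at C3, HBr shifts the halogen to C5 and loss of HBr across C5–C6 gives a dienone that tautomerises to the resorcylate, while one equivalent of bromine and limited heating should suppress ring bromination and ester cleavage.

Step 4
Reactants: 9 methyl 2-heptyl-4,6-dihydroxybenzoate
Product: 10 methyl 2-heptyl-6-hydroxy-4-methoxybenzoate
Conditions: MeI (1.05 equiv), K2CO3, acetone, reflux
Reagents that add atoms: iodomethane, CI
Why: Williamson ether synthesis that is site-selective because the hydroxyl ortho to the ester is held in a hydrogen bond to the carbonyl, so one equivalent of iodomethane alkylates only the free, more acidic C4 hydroxyl.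

Step 5
Reactants: 10 methyl 2-heptyl-6-hydroxy-4-methoxybenzoate
Product: 11 2-heptyl-6-hydroxy-4-methoxybenzoic acid
Conditions: KOH, DMSO–H2O, 90 °C; then aq. HCl, 0 °C
Reagents that add atoms: potassium hydroxide, [K+].[OH-]
Why: Saponification of the hindered salicylate ester works in aqueous DMSO because poorly solvated hydroxide is reactive enough there, and cold acidification avoids loss of CO2.

Step 6
Reactants: 9 methyl 2-heptyl-4,6-dihydroxybenzoate
Product: 12 2-heptyl-4,6-dihydroxybenzoic acid
Conditions: KOH, DMSO–H2O, 70 °C, N2; then aq. HCl, 0 °C
Reagents that add atoms: potassium hydroxide, [K+].[OH-]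
Why: Saponification in which the resorcylate is kept as its salt at moderate temperature under nitrogen and protonated only in the cold, because the free acid decarboxylates on heating.

Step 7
Reactants: 12 2-heptyl-4,6-dihydroxybenzoic acid; 13 benzyl bromide
Product: 14 benzyl 2-heptyl-4,6-dihydroxybenzoate
Conditions: KHCO3, DMF, rt
Reagents that add atoms: benzyl bromide (13), BrCc1ccccc1
Why: SN2 O-alkylation of the carboxylate under hydrogencarbonate, a base strong enough to deprotonate only the carboxylic acid, so both phenols should stay free.

Step 8
Reactants: 11 2-heptyl-6-hydroxy-4-methoxybenzoic acid; 14 benzyl 2-heptyl-4,6-dihydroxybenzoate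
Product: 16 benzyl 2-heptyl-4-[(2-heptyl-6-hydroxy-4-methoxybenzoyl)oxy]-6-hydroxybenzoate (para-depside), via mixed trifluoroacetic anhydride 15 (not isolated)
Conditions: (CF3CO)2O, toluene, rt
Reagents that add atoms: none
Why: Depside esterification through the mixed trifluoroacetic anhydride is a standard method for unprotected o-hydroxybenzoic acids, and of the two phenols of 14 only the unchelated, unhindered C4 hydroxyl should be acylated.

Step 9
Reactants: 16 para-depside; 13 benzyl bromide
Product: 18 benzyl 2-{4-[(benzyloxy)carbonyl]-3-heptyl-5-hydroxyphenoxy}-6-heptyl-4-methoxybenzoate (diaryl ether dibenzyl ester), via potassium carboxylate 17 (not isolated)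
Conditions: K2CO3 (1.1 equiv), dry DMSO, rt → 50 °C; then BnBr (1.05 equiv), rt
Reagents that add atoms: benzyl bromide (13), BrCc1ccccc1
Why: Smiles rearrangement of a depside, in which the C6 phenoxide of ring A adds to C4' of ring B (para to the benzyl ester) through a six-membered spiro Meisenheimer adduct and irreversible release of the ring A carboxylate moves ring B from the carboxyl oxygen to the phenol oxygen; that carboxylate is then the best nucleophile in the flask and is benzylated by SN2 while the chelated C2' phenol stays free.

Step 10
Reactants: 18 diaryl ether dibenzyl ester; 19 methanol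
Product: 21 benzyl 2-({4-[(benzyloxy)carbonyl]-5-heptyl-6,6-dimethoxy-3-oxocyclohexa-1,4-dien-1-yl}oxy)-6-heptyl-4-methoxybenzoate (ring B quinone monoketal), via C5'-methoxyphenol 20 (not isolated)
Conditions: graphite anode, Pt cathode, undivided cell, Et4NOTs, 2,6-lutidine, MeOH–CH2Cl2 (4:1), constant current (about 5 mA cm−2), 4.2–4.5 F mol−1, 0 °C
Reagents that add atoms: methanol (19), CO
Why: Proton-coupled loss of two electrons from the C2' phenol (2,6-lutidine takes the proton) gives a phenoxenium ion with positive charge on C1', C3' and C5'; methanol, present as solvent, adds at the para carbon C5' and tautomerisation gives methoxyphenol 20. The new para-methoxy group makes 20 easier to oxidise than 18, so it is consumed as it forms: a second two-electron oxidation gives a cation at C5' stabilised by that methoxy oxygen, a second methanol adds, and the non-aromatic, electron-poor ketal 21 is no longer oxidisable at the working potential, while the four protons are reduced to hydrogen at the cathode and the undivided cell stays near neutral. The closest known reaction type is the anodic oxidation of para-unsubstituted phenols and of 4-methoxyphenols in methanol to 4,4-dimethoxycyclohexa-2,5-dienones. No ring is closed and no stereocentre arises, because C5' ends up with two identical methoxy groups. The step needs chemoselectivity for ring B over the ring A diether and the benzylic C–H bonds, secured by ring B carrying the only O–H group (only it has access to the low-potential proton-coupled pathway, and a low current density holds the anode at that potential), and site selectivity for C5', secured by C5' being the only para position, by C1' being blocked by the ester, and by the C6' heptyl group lying meta to the phenol oxygen so that no quinone methide can form. The cold, lutidine-buffered medium is chosen because C4' of 21 is the β-carbon of an enone that bears an aryloxide leaving group, which free methoxide would displace.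

Step 11
Reactants: 21 ring B quinone monoketal
Product: 20 benzyl 2-{4-[(benzyloxy)carbonyl]-3-heptyl-5-hydroxy-2-methoxyphenoxy}-6-heptyl-4-methoxybenzoate
Conditions: Zn dust, AcOH–THF (dry), 0 °C → rt
Reagents that add atoms: none
Why: Dissolving-metal reduction of a quinone monoketal, in which two electrons and two protons convert the dienone into the phenol with expulsion of one C5' methoxy group as methanol, driven by rearomatisation, while the benzyl esters and the vinylic C4'–OAr bond are inert to zinc in acetic acid.

Step 12
Reactants: 20 dibenzyl ester of the target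
Product: 22 2-(4-carboxy-3-heptyl-5-hydroxy-2-methoxyphenoxy)-6-heptyl-4-methoxybenzoic acid (target)
Conditions: H2 (1 atm), 10% Pd/C, EtOAc, rt
Reagents that add atoms: none
Why: Catalytic hydrogenolysis of both benzyl esters under neutral conditions at room temperature should free the two acids without the heat, acid or base that could decarboxylate the ring B salicylic acid.

**Compound list**

1 | octanal | CCCCCCCC=O | starting material
2 | 1-(triphenyl-λ5-phosphanylidene)propan-2-one | CC(=O)C=P(c1ccccc1)(c1ccccc1)c1ccccc1 | starting material
3 | (E)-undec-3-en-2-one | CCCCCCC/C=C/C(C)=O | intermediate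
4 | dimethyl malonate | COC(=O)CC(=O)OC | starting material
5 | dimethyl 2-(2-oxoundecan-4-yl)malonate (racemic Michael adduct, not isolated) | CCCCCCCC(CC(C)=O)C(C(=O)OC)C(=O)OC | intermediate
6 | methyl 6-heptyl-2-hydroxy-4-oxocyclohex-2-ene-1-carboxylate (racemic, enolised 1,3-dione) | CCCCCCCC1CC(=O)C=C(O)C1C(=O)OC | intermediate
7 | methyl 3-bromo-6-heptyl-2-hydroxy-4-oxocyclohex-2-ene-1-carboxylate (racemic, not isolated) | CCCCCCCC1CC(=O)C(Br)=C(O)C1C(=O)OC | intermediate
8 | methyl 5-bromo-6-heptyl-2-hydroxy-4-oxocyclohex-2-ene-1-carboxylate (racemic, not isolated) | CCCCCCCC1C(Br)C(=O)C=C(O)C1C(=O)OC | intermediate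
9 | methyl 2-heptyl-4,6-dihydroxybenzoate | CCCCCCCc1cc(O)cc(O)c1C(=O)OC | intermediate
10 | methyl 2-heptyl-6-hydroxy-4-methoxybenzoate | CCCCCCCc1cc(OC)cc(O)c1C(=O)OC | intermediate
11 | 2-heptyl-6-hydroxy-4-methoxybenzoic acid | CCCCCCCc1cc(OC)cc(O)c1C(=O)O | intermediate
12 | 2-heptyl-4,6-dihydroxybenzoic acid | CCCCCCCc1cc(O)cc(O)c1C(=O)O | intermediate
13 | benzyl bromide | BrCc1ccccc1 | starting material
14 | benzyl 2-heptyl-4,6-dihydroxybenzoate | CCCCCCCc1cc(O)cc(O)c1C(=O)OCc1ccccc1 | intermediate
15 | 2-heptyl-6-hydroxy-4-methoxybenzoic trifluoroacetic anhydride (not isolated) | CCCCCCCc1cc(OC)cc(O)c1C(=O)OC(=O)C(F)(F)F | intermediate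
16 | benzyl 2-heptyl-4-[(2-heptyl-6-hydroxy-4-methoxybenzoyl)oxy]-6-hydroxybenzoate (para-depside) | CCCCCCCc1cc(OC)cc(O)c1C(=O)Oc1cc(O)c(C(=O)OCc2ccccc2)c(CCCCCCC)c1 | intermediate
17 | potassium 2-{4-[(benzyloxy)carbonyl]-3-heptyl-5-hydroxyphenoxy}-6-heptyl-4-methoxybenzoate (not isolated) | CCCCCCCc1cc(OC)cc(Oc2cc(O)c(C(=O)OCc3ccccc3)c(CCCCCCC)c2)c1C(=O)[O-].[K+] | intermediate
18 | benzyl 2-{4-[(benzyloxy)carbonyl]-3-heptyl-5-hydroxyphenoxy}-6-heptyl-4-methoxybenzoate | CCCCCCCc1cc(OC)cc(Oc2cc(O)c(C(=O)OCc3ccccc3)c(CCCCCCC)c2)c1C(=O)OCc1ccccc1 | intermediate
19 | methanol | CO | starting material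
20 | benzyl 2-{4-[(benzyloxy)carbonyl]-3-heptyl-5-hydroxy-2-methoxyphenoxy}-6-heptyl-4-methoxybenzoate (transient in step 10, isolated in step 11) | CCCCCCCc1cc(OC)cc(Oc2cc(O)c(C(=O)OCc3ccccc3)c(CCCCCCC)c2OC)c1C(=O)OCc1ccccc1 | intermediate
21 | benzyl 2-({4-[(benzyloxy)carbonyl]-5-heptyl-6,6-dimethoxy-3-oxocyclohexa-1,4-dien-1-yl}oxy)-6-heptyl-4-methoxybenzoate | CCCCCCCC1=C(C(=O)OCc2ccccc2)C(=O)C=C(Oc2cc(OC)cc(CCCCCCC)c2C(=O)OCc2ccccc2)C1(OC)OC | intermediate
22 | 2-(4-carboxy-3-heptyl-5-hydroxy-2-methoxyphenoxy)-6-heptyl-4-methoxybenzoic acid (achiral) | CCCCCCCc1cc(OC)cc(Oc2cc(O)c(C(=O)O)c(CCCCCCC)c2OC)c1C(=O)O | target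

**Total step count:** 12. **Longest linear sequence:** 10 (steps 1–3, then 4–5 or 6–7, then 8–12).

**Steps most likely to fail**

1. Step 10. Three processes could erode the step.
   - The chelated, ester-deactivated C2' phenol may be oxidised too close to the potential of the ring A diether, so ring A or benzylic C–H methoxylation could intrude.
   - Phenoxyl radical coupling could foul the anode.
   - Methanol could displace the ring A aryloxide from C4' of the dienone once it has formed.

   The fallback avoids dearomatisation and brings the oxygen in as an electrophile. It sets out from 18. Elbs persulfate oxidation (K2S2O8, aq. KOH–pyridine, 0 °C → rt), in which the C2' phenolate attacks peroxydisulfate through its para carbon, should give the C5' O-sulfate of 18 as its potassium salt F1. Mild acid hydrolysis then gives the C5'-hydroxy derivative of 18 (C2',C5' hydroquinone) F2. One equivalent of MeI with K2CO3 in acetone methylates only the unchelated C5' hydroxyl. The fallback rejoins the route at 20 and makes steps 10 and 11 unnecessary.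

2. Step 9. Ipso attack may be sluggish, because ring B is activated by a single para ester and is deactivated whenever its own C2' phenol is deprotonated. Slow rearrangement would give time for cleavage of the depside ester by traces of water and for O-benzylation of a phenol.

   The fallback forms the ether bond by cross-coupling and sets out from 11 and 14. Acid 11 is benzylated (BnBr, KHCO3, DMF) to benzyl 2-heptyl-6-hydroxy-4-methoxybenzoate F3. Its phenol is converted with Tf2O and pyridine into benzyl 2-heptyl-4-methoxy-6-(trifluoromethylsulfonyloxy)benzoate F4. Buchwald–Hartwig-type C–O coupling of F4 with the free, unhindered C4 hydroxyl of 14 (Pd(OAc)2, tBuXPhos, K3PO4, toluene, 100 °C) should then give the diaryl ether, with the chelated hydroxyl of 14 staying out of the reaction. The fallback rejoins the route at 18 and bypasses steps 8 and 9.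

3. Step 6. The electron-rich resorcylate may lose CO2 during the saponification or on acidification, which would drain material to the resorcinol.

   The fallback masks the phenols first and sets out from 9.
   - MOMCl with NaH in DMF gives methyl 2-heptyl-4,6-bis(methoxymethoxy)benzoate F5.
   - Saponification (KOH, aq. DMSO, 100 °C, citric acid work-up) gives 2-heptyl-4,6-bis(methoxymethoxy)benzoic acid F6, which lacks the free phenols that drive decarboxylation.
   - BnBr with KHCO3 in DMF gives benzyl 2-heptyl-4,6-bis(methoxymethoxy)benzoate F7.
   - HCl in MeOH–THF removes both acetals without touching the hindered benzyl ester.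

   The fallback rejoins the route at 14.

**Further compounds**

F1 | step 10 | C5' O-sulfate of 18, potassium salt | CCCCCCCc1cc(OC)cc(Oc2cc(O)c(C(=O)OCc3ccccc3)c(CCCCCCC)c2OS(=O)(=O)[O-])c1C(=O)OCc1ccccc1.[K+]
F2 | step 10 | C5'-hydroxy derivative of 18 (C2',C5' hydroquinone) | CCCCCCCc1cc(OC)cc(Oc2cc(O)c(C(=O)OCc3ccccc3)c(CCCCCCC)c2O)c1C(=O)OCc1ccccc1
F3 | step 9 | benzyl 2-heptyl-6-hydroxy-4-methoxybenzoate | CCCCCCCc1cc(OC)cc(O)c1C(=O)OCc1ccccc1
F4 | step 9 | benzyl 2-heptyl-4-methoxy-6-(trifluoromethylsulfonyloxy)benzoate | CCCCCCCc1cc(OC)cc(OS(=O)(=O)C(F)(F)F)c1C(=O)OCc1ccccc1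
F5 | step 6 | methyl 2-heptyl-4,6-bis(methoxymethoxy)benzoate | CCCCCCCc1cc(OCOC)cc(OCOC)c1C(=O)OC
F6 | step 6 | 2-heptyl-4,6-bis(methoxymethoxy)benzoic acid | CCCCCCCc1cc(OCOC)cc(OCOC)c1C(=O)O
F7 | step 6 | benzyl 2-heptyl-4,6-bis(methoxymethoxy)benzoate | CCCCCCCc1cc(OCOC)cc(OCOC)c1C(=O)OCc1ccccc1
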